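The numbers in the tables were generated by integration with constants of no real substance; noise was put on by code.

I started from the two progress curves.

common to all: starting material 0.10 M; fresh partner 0.105 M

| charge | coupling partner | protic impurity | temperature | remark | time |
|---|---|---|---|---|---|
| ochre | 0.15 M | 2 mM | 50 °C | run made earlier |  |
| amber | 0.22 M | 2 mM | 72 °C | run made earlier |  |
| east | 0.300 M | 2.00 mM | 60 °C |  | 10 min |
| north-west | 0.300 M | 2.00 mM | 80 °C |  | 10 min |
| west | 0.300 M | 2.00 mM | 40 °C |  | 10 min |
| south | 0.300 M | 2.00 mM |  | at 40 °C until 2.0 min, from then on at 80 °C | 10 min |

- ochre (time / min: target / %): 0.833: 1.0; 2.50: 5.2; 5.00: 9.3; 6.00: 10.0; 10.0: 16.1; 12.0: 15.6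
- amber (time / min: target / %): 0.667: 8.8; 1.33: 14.6; 2.00: 19.3; 3.00: 21.9; 4.00: 22.6

(standard deviation of a reading: 1 percentage point)

- which flask leads in amount of target, in percent of the starting material charged ("all alike" within 1.5 percentage points) (east / north-west / west / south / all alike)
- how much target is there at the end, in percent of the starting material charged: east
- how much target is there at the end, in percent of the starting material charged: north-west
- how much target is there at the end, in percent of the starting material charged: west
- how much target is there at the end, in percent of the starting material charged: south

- a reading or a percentage of target counts all its forms, free or not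

The last two readings differed by 0.5 percentage points in ochre and by 0.7 points in amber, inside the scatter of 1 point, so I treated each run as near a plateau, an assumption those readings cannot prove for ochre, and I solved each curve at its two ends and joined them. At the late end I read a plateau of 15.8% in ochre, the mean of its last two readings, and took 22.6% in amber. Dividing the odds of each plateau by c(coupling partner) gave a selectivity factor of 1.26 /M in ochre and 1.33 /M in amber, so with their mean, 1.29 /M, I set the ceiling at c(coupling partner) = 0.300 M to 27.9%.

At the early end the line from the origin through an early reading, the second in ochre and the first in amber, meets the plateau at a time equal to plateau over the slope of that line, which read 7.62 min in ochre and 1.71 min in amber. Interpolating its logarithm in temperature, and ignoring that the two runs also differ in coupling partner, I got 3.87 min for east. This crossover time, the moment the early line meets the plateau at the flask's temperature, was what I carried.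

For east at 10 min the early line stood at 72.2%, higher than the ceiling, so my upper bound was the ceiling. Joining the two ends by a single exponential gave my lower bound, 25.8%. For north-west the same extrapolation gave 0.995 min, much shorter than the run, and a lower end of 27.9%.

The forecast named east, with 29.3% for east, 29% for north-west, 16.5% for west and 29.2% for south, and wrote: “The top three are close, and I lean slightly to east.” Its east lay outside my bracket, above the ceiling.

The flasks gave 27.1% for east, inside my bracket, 8.08% for north-west, 20.2% for west and 10.4% for south. So east led, as forecast, but north-west stood 20 points under my lower end, with 25.1% of over-reaction product beside its target at 10.0 min.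

    starting material + coupling partner → open intermediate (k = 0.232 /M/s, Ea = 72.0 kJ/mol)
    coupling partner + fresh partner → second intermediate (k = 0.521 /M/s, Ea = 37.0 kJ/mol)
    open intermediate + second intermediate → target (k = 0.0281 /M/s, Ea = 50.0 kJ/mol)
    2 second intermediate → homo product (k = 0.0458 /M/s, Ea = 70.0 kJ/mol)
    starting material + protic impurity → quenched substrate (k = 8.28 /M/s, Ea = 43.0 kJ/mol)
    target → over-reaction product (k = 4.73 × 10⁻⁴ /s, Ea = 89.0 kJ/mol)
    fresh partner + target ⇌ idle adduct, settled at all times (K = 6.29 /M, ΔH = −21.0 kJ/mol)
    (constants at 60 °C)

The crossover time also serves a reading of east taken at 2.5 min, where the early line gives 18.1%, less than the ceiling, the joined curve gives 13.3%, and that neighbour flask held 17.0%.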